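In this flask the substrate units are conserved: solid, dissolved, target with solid product, and homo dimer counted twice sum to the charge at each moment, so what I watch is the race for the solid between coupling and dimerisation.

    solid substrate ⇌ dissolved substrate, rate k1*(cs1 - [dissolved substrate]) while solid is left; crystals form when [dissolved substrate] > cs1 (cs1 = 1.4 mM, k1 = 0.90 s⁻¹)
    dissolved substrate + reagent → target (k2 = 6.4 M⁻¹ s⁻¹)
    solid product ⇌ target, rate k3*(cs3 - [target]) while solid is left; crystals form when [target] > cs3 (cs3 = 0.39 mM, k3 = 1.1 s⁻¹)
    reagent ⇌ dormant form (K4 = 1.4, k4 = 0.051 s⁻¹)
    2 solid substrate → homo dimer (k5 = 0.52 M⁻¹ s⁻¹)

solid substrate 0.020 M; reagent 1.05 equiv; time 12 min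

- percent here means solid substrate units held: one homo dimer counts as two
- what is said of target includes solid product
- two of one species on the left: rate k times its square, two consumed each time
- solid substrate, solid product is a solid; its amount is given per volume of the solution
- at the start none of the solid substrate is in solution
- dissolved substrate means what is dissolved; the solid is not counted in it
- run time (flask): 12 min

1. the target and solid product together standing at 12 min, as a percentage of the solid substrate charged
2. concentration of dissolved substrate in solution at 12 min, in percent of saturation

I reckon the coupling rate first. With the charged 0.0210 M of reagent free and the solution saturated, it starts at 1.88 × 10⁻⁴ M s⁻¹. Dissolution can deliver 0.00126 M s⁻¹, which is faster, so I hold [dissolved substrate] at saturation while solid lasts. The exchange with the dormant form has a relaxation half-life of 0.132 min, much shorter than the run, so I treat it as at equilibrium, and it slows the rate by the free fraction 0.417. If 0.5 of the charge couples, the reagent spent on average slows it by a further 0.762. That leaves 5.97 × 10⁻⁵ M s⁻¹.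

The solid's loss to homo dimer starts at 4.16 × 10⁻⁴ M s⁻¹, faster than that. I carry the crossover level S*, the [solid substrate] at which loss to homo dimer equals the coupling rate: 0.00758 M. Integrating both losses, the solid that couples is S* times the arctangent of the undissolved charge over S*. That ratio is 2.45; I halve the angle once and apply a rational estimate of the arctangent to the half, which gives about 1.18 radians. Adding the saturated solution gives 0.0104 M, or 51.8%. My solid reaches zero at 2.50 min. After that, dissolved substrate decays pseudo-first-order at 0.0284 s⁻¹, which leaves <0.001% of saturation.

The forecast gives 52% and <0.001%, holding that “the solid is gone in about 2.5 minutes with roughly half of the substrate converted to target”. My yield is lower.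

The flask gives 54.9% and 0%. At 1.20 min its solid substrate stands at 0.00509 M, already below S*. From there to 6.00 min, homo dimer moves from 41.6% to 45.1%, while target with solid product moves from 26.3% to 54.9%.

For the neighbour flask charged with 0.050 M, S* becomes 0.0120 M, the ratio 4.06 and the arctangent, by the same estimate, 1.33, so I expect 34.6%. That flask gives 37.1%.

The numbers are made up; the result is computed.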